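Start with the easy thing: read across the rows. In both earlier runs the Z readings stay flat within the scatter from the first sample on, although Z remains, with a mean z, the fraction of Z left, of 3.54% in winter and 50.7% in spring.

| flask | Z | Q | remark | time |
|---|---|---|---|---|
| winter | 0.25 M (fed, over 12 min) | 1 M | run made earlier |  |
| spring | 1 M (fed, over 12 min) | 1 M | run made earlier |  |
| flask | 0.50 M (fed, over 12 min) | 1.00 M |  | 30 h |

| run | time / h | Z / % | E / % | G / % |
|---|---|---|---|---|
| winter | 5.00 | 3.4 | 33.8 | 50.0 |
| winter | 10.0 | 3.9 | 34.0 | 50.5 |
| winter | 15.0 | 3.0 | 32.9 | 49.2 |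
| winter | 20.0 | 3.6 | 33.4 | 48.6 |
| winter | 25.0 | 3.8 | 32.9 | 48.8 |
| spring | 2.00 | 50.5 | 32.1 | 8.6 |
| spring | 4.00 | 50.6 | 31.9 | 8.9 |
| spring | 6.00 | 49.9 | 32.1 | 8.2 |
| spring | 12.0 | 51.0 | 32.1 | 8.7 |
| spring | 25.0 | 51.3 | 31.5 | 8.4 |

(readings scatter by 0.5 percentage points)

- the analysis behind the earlier runs scatters by 0.5 percentage points, standard deviation
- the reaction counts as stopped when no species that holds the Z changes by six tenths of a point or more over the second half of the time

- at 30 h, what has stopped the reaction, if anything has (forward and back rates have come level / it is still moving / all of Z has reacted / Q has run out first)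
- conversion of Z at 30 h
- amount of E at 30 h, in percent of the Z charged
- amount of G at 30 h, in percent of the Z charged

Suppose that Z falls in proportion to Q, and that Q falls in proportion to itself times whatever takes it, which grows in step with the Z charged. Divide the first rate by the second and time drops out, leaving how far ln z falls per unit of Q spent. If the whole Q charge was spent, winter gives 0.835 and spring 0.680: this is the reach R, the Z charge times −ln z divided by the Q charge.

Now take two extreme versions of the new flask. With winter's reach it keeps 18.8% of its Z, and with spring's 25.7%. The real flask should lie between them, since R fell as the ratio of Z to Q rose, and this flask's ratio is higher than winter's and lower than spring's. Spring's ratio is twice this flask's, which is twice winter's, so I take the mean reach, 0.758. That leaves 22.0% of the Z, a conversion of 78.0%.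

The forecast, expecting “Q exhausted and a frozen mixture”, says Q has run out first, with conversion 77%, E 43% and G 24%. The flask gives Q has run out first, with conversion 76.1%, E 42.8% and G 20.5%.

    Z + Q → E (k = 0.00540 M⁻¹ s⁻¹)
    Z + Q → L (k = 0.00129 M⁻¹ s⁻¹)
    Q + E → G (k = 0.00228 M⁻¹ s⁻¹)
    Q + L → G (k = 8.08 × 10⁻⁴ M⁻¹ s⁻¹)
    2 Q → X (k = 0.00113 M⁻¹ s⁻¹)

In the new flask Q, the limiting reagent, has 0% of its charge left at 30.0 h, and its reach is 0.716, below the reach read from winter and above the one read from spring. Now cut Z to 0.20 M with Q unchanged. That neighbour's ratio of Z to Q lies closer to winter's than to the new flask's, so use winter's reach: −ln z comes to 4.18, which leaves 1.54% of the Z. The neighbour flask ends with 1.28% of its Z at 30.0 h.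

The runs were computed on assumed constants; noise was put on by code.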